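The target's only sp3 ring atoms are the two C(CH3)2 carbons, C4 of each terminal 2-butanoyl-3,5-dihydroxycyclohexa-2,5-dienone (filicinic) ring. Taking one methyl off each in retrosynthesis leaves a fully aromatic tetramer: four butanoylphloroglucinol rings joined by three CH2 bridges, with one C-methyl on each end ring. The key step exploits these two methyl-bearing ring carbons. As part of an ambident phenoxide, each accepts a second methyl from iodomethane, so one operation forms both quaternary carbons and dearomatises both end rings. The tetramer is assembled convergently from two Friedel–Crafts ketones, formaldehyde and a Mannich base.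

Key step: step 6

Remark on the chemistry: the target has no stereocentre and is achiral, so no enantiomer has to be chosen; it is drawn as one enol tautomer of its two terminal triketone rings.
Remark on the structures: the tetramer and the target were checked atom by atom (C45H52O16 plus two CH2 gives C47H56O16) and need no correction; paraformaldehyde is a polymer, HO(CH2O)nH, and is entered with the SMILES of the formaldehyde unit it delivers.
Remark on the precursor: compound 13 is made and used with all twelve hydroxyl groups free, because the phenoxides are the nucleophiles of step 6 and any O-protection would shut the dearomatisation down.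

Step 1
Reactants: 1 phloroglucinol (anhydrous); 2 butyryl chloride (1.0 equiv)
Product: 3 1-(2,4,6-trihydroxyphenyl)butan-1-one (butyrylphloroglucinol)
Conditions: AlCl3 (4 equiv), PhNO2/CH2Cl2, 0 °C → 45 °C; then ice, 1 M HCl
Reagents that add atoms: butyryl chloride, CCCC(Cl)=O
Why: Friedel–Crafts acylation of the strongly activated triol (directly or by O-acylation and Fries shift under AlCl3) should stop at the monoketone, because the aluminium-chelated aryl ketone is deactivated and only one equivalent of acid chloride is offered.

Step 2
Reactants: 4 2,4,6-trihydroxytoluene; 2 butyryl chloride (1.0 equiv)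
Product: 5 1-(2,4,6-trihydroxy-3-methylphenyl)butan-1-one
Conditions: AlCl3 (4 equiv), PhNO2/CH2Cl2, 0 °C → 45 °C; then ice, 1 M HCl
Reagents that add atoms: butyryl chloride, CCCC(Cl)=O
Why: The same Friedel–Crafts acylation should give a single regioisomer, since the two free ring carbons of 4 are equivalent, and it leaves exactly one open ring position in 5.

Step 3
Reactants: 3 butyrylphloroglucinol (4 equiv per CH2O); 6 paraformaldehyde
Product: 8 bis(3-butanoyl-2,4,6-trihydroxyphenyl)methane, via hydroxymethyl ketone 7 (not isolated)
Conditions: (CH2O)n (0.25 equiv as CH2O, predissolved in warm aq NaOH), 0.5 M aq NaOH, 0 °C, Ar, 20 min; then 1 M HCl; excess 3 recovered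
Reagents that add atoms: formaldehyde (from paraformaldehyde), C=O
Why: Lederer–Manasse hydroxymethylation of the phenoxide gives 7, which loses hydroxide to a quinone methide that a second phenoxide traps (phenol–formaldehyde condensation); the excess of 3 should hold the reaction at the dimer, and the two free carbons of 3 are equivalent, so only one constitution of 8 can form.

Step 4
Reactants: 5 1-(2,4,6-trihydroxy-3-methylphenyl)butan-1-one; 6 paraformaldehyde; 9 dimethylamine
Product: 10 1-{3-[(dimethylamino)methyl]-2,4,6-trihydroxy-5-methylphenyl}butan-1-one
Conditions: (CH2O)n (1.5 equiv), Me2NH (40% aq, 1.6 equiv), EtOH, rt, 30 min; then 5, 0 °C → rt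
Reagents that add atoms: formaldehyde (from paraformaldehyde), C=O; dimethylamine, CNC
Why: Mannich reaction at the single free ring carbon of 5 with the premixed hemiaminal/iminium; the excess of amine and formaldehyde and the low temperature should keep the product from alkylating a second molecule of 5, and 10 should crystallise as its inner salt.

Step 5
Reactants: 8 bis(3-butanoyl-2,4,6-trihydroxyphenyl)methane (1 equiv); 10 Mannich base (2.3 equiv)
Product: 13 bis[3-butanoyl-5-(3-butanoyl-2,4,6-trihydroxy-5-methylbenzyl)-2,4,6-trihydroxyphenyl]methane (all-aromatic tetramer), via o-quinone methide 11 (not isolated), via mono-capped trimer 12 (not isolated)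
Conditions: 1,4-dioxane, 100 °C, Ar stream (sweeps out Me2NH); then dilute HCl wash, crystallisation
Reagents that add atoms: none
Why: Thermal loss of dimethylamine from the ortho-hydroxybenzylamine gives 11, which the one free ring carbon of each half of 8 captures in a Michael-type Friedel–Crafts alkylation (Mannich-base alkylation of phenols); both partners are monofunctional here, so capping should end at the fully substituted tetramer.

Step 6
Reactants: 13 all-aromatic tetramer; 14 iodomethane (2.2 equiv)
Product: 16 bis{3-butanoyl-5-[(5-butanoyl-2,4-dihydroxy-3,3-dimethyl-6-oxocyclohexa-1,4-dien-1-yl)methyl]-2,4,6-trihydroxyphenyl}methane (target), via mono-methylated tetramer 15 (not isolated)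
Conditions: NaOMe (6.5 equiv), MeI (2.2 equiv, slow addition), degassed MeOH, 0 °C → rt, Ar, dark; then cold 1 M HCl, crystallisation
Reagents that add atoms: iodomethane, CI
Why: Methoxide turns 13 into its polyphenoxide, and in each end ring the ambident phenoxide attacks iodomethane (SN2) through the ring carbon that already carries CH3, which lies ortho and para to the oxygens; this creates the C(CH3)2 carbon and leaves the ring as the enolate of a cross-conjugated β-triketone, first in 15 and then at the second end. The closest known reaction is the C-methylation of C-methylated acylphloroglucinols with MeI and alkoxide to acylfilicinic acids, here run twice on one molecule. No ring is closed and no stereocentre arises, since each new quaternary carbon carries two identical methyl groups and the product is achiral. The step needs alkylation at carbon, not oxygen, and at the two CH3-bearing carbons, not the six ring carbons that carry a CH2 bridge: hydrogen-bonding methanol and the soft iodide favour carbon, and a methyl-substituted carbon is more accessible than one flanked by an arylmethyl arm. Each methylated ring becomes a strongly acidic triketone whose delocalised anion is a poor nucleophile, so with about two equivalents of MeI the reaction should stop at two new C–CH3 bonds. Cold, oxygen-free conditions and a short contact time with base are chosen to limit base-induced exchange of the methylene bridges.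

Compound list
1 | phloroglucinol (benzene-1,3,5-triol) | Oc1cc(O)cc(O)c1 | starting material
2 | butyryl chloride | CCCC(Cl)=O | starting material
3 | 1-(2,4,6-trihydroxyphenyl)butan-1-one (butyrylphloroglucinol) | CCCC(=O)c1c(O)cc(O)cc1O | intermediate
4 | 2,4,6-trihydroxytoluene (2-methylbenzene-1,3,5-triol) | Cc1c(O)cc(O)cc1O | starting material
5 | 1-(2,4,6-trihydroxy-3-methylphenyl)butan-1-one | CCCC(=O)c1c(O)cc(O)c(C)c1O | intermediate
6 | paraformaldehyde (polymer; SMILES of the formaldehyde unit it delivers) | C=O | starting material
7 | 1-[2,4,6-trihydroxy-3-(hydroxymethyl)phenyl]butan-1-one | CCCC(=O)c1c(O)cc(O)c(CO)c1O | intermediate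
8 | bis(3-butanoyl-2,4,6-trihydroxyphenyl)methane (central dimer) | CCCC(=O)c1c(O)cc(O)c(Cc2c(O)cc(O)c(C(=O)CCC)c2O)c1O | intermediate
9 | dimethylamine | CNC | starting material
10 | 1-{3-[(dimethylamino)methyl]-2,4,6-trihydroxy-5-methylphenyl}butan-1-one (Mannich base) | CCCC(=O)c1c(O)c(C)c(O)c(CN(C)C)c1O | intermediate
11 | 2-butanoyl-3,5-dihydroxy-4-methyl-6-methylidenecyclohexa-2,4-dien-1-one (o-quinone methide) | CCCC(=O)C1=C(O)C(C)=C(O)C(=C)C1=O | intermediate
12 | mono-capped trimer: central dimer 8 carrying one (3-butanoyl-2,4,6-trihydroxy-5-methylphenyl)methyl group on one free ring carbon | CCCC(=O)c1c(O)c(C)c(O)c(Cc2c(O)c(Cc3c(O)cc(O)c(C(=O)CCC)c3O)c(O)c(C(=O)CCC)c2O)c1O | intermediate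
13 | bis[3-butanoyl-5-(3-butanoyl-2,4,6-trihydroxy-5-methylbenzyl)-2,4,6-trihydroxyphenyl]methane (all-aromatic tetramer) | CCCC(=O)c1c(O)c(C)c(O)c(Cc2c(O)c(Cc3c(O)c(Cc4c(O)c(C)c(O)c(C(=O)CCC)c4O)c(O)c(C(=O)CCC)c3O)c(O)c(C(=O)CCC)c2O)c1O | intermediate
14 | iodomethane | CI | starting material
15 | mono-methylated tetramer: 13 with one end ring converted into the 5-butanoyl-2,4-dihydroxy-3,3-dimethyl-6-oxocyclohexa-1,4-dien-1-yl unit | CCCC(=O)C1=C(O)C(C)(C)C(O)=C(Cc2c(O)c(Cc3c(O)c(Cc4c(O)c(C)c(O)c(C(=O)CCC)c4O)c(O)c(C(=O)CCC)c3O)c(O)c(C(=O)CCC)c2O)C1=O | intermediate
16 | bis{3-butanoyl-5-[(5-butanoyl-2,4-dihydroxy-3,3-dimethyl-6-oxocyclohexa-1,4-dien-1-yl)methyl]-2,4,6-trihydroxyphenyl}methane (achiral) | CCCC(=O)C1=C(O)C(C)(C)C(O)=C(Cc2c(O)c(Cc3c(O)c(CC4=C(O)C(C)(C)C(O)=C(C(=O)CCC)C4=O)c(O)c(C(=O)CCC)c3O)c(O)c(C(=O)CCC)c2O)C1=O | target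

Total step count: 6. Longest linear sequence: 4 steps (steps 1, 3, 5, 6 or steps 2, 4, 5, 6).

Steps most likely to fail

Step 6. Methylation may spread to the bridge-bearing ring carbons or to oxygen, may stall after one end, and the alkaline medium may cleave and re-form the methylene bridges (retro-Michael/Michael exchange), scrambling the chain. The fallback moves the C-methylation to the monomer stage. It sets out from 3, which with MeI (about 3 equiv) and NaOMe in MeOH should give butyrylfilicinic acid F1 after separation from under- and over-methylated congeners. A Mannich reaction at its one free ring carbon with paraformaldehyde and dimethylamine in EtOH should then give the aminomethyl triketone F2. Heating F2 (2.3 equiv) with the central dimer 8 in dioxane, as in step 5, should deliver the target directly, so the fallback comes back to the route at 16.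

Step 5. The quinone methide may be captured at already substituted ring carbons (ipso attack with loss of an aminomethyl or methylene unit), leading to the symmetrical dimer of the end unit and to scrambled oligomers, or the second capping may lag. The fallback reverses the roles of the partners. It sets out from 8, whose two free ring carbons should undergo a double Mannich reaction with paraformaldehyde and dimethylamine in EtOH to give the bis-Mannich base F3. Heating F3 in dioxane with an excess (4–5 equiv) of the monofunctional ketone 5 should then cap both ends, and the fallback comes back to the route at 13.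

Step 3. The condensation may run past the dimer, because 8 still has two free ring carbons, and separation of oligomers from recovered 3 may be poor. The fallback builds the chain from the outside in. It sets out from 10, which on heating in dioxane with an excess (4 equiv) of 3 should give the unsymmetrical dimer F4 with a single free ring carbon. Treating F4 (2 equiv) with paraformaldehyde (1 equiv as CH2O) in cold dilute aqueous NaOH, then acid, should join two molecules through the last methylene bridge; the condensation cannot go further, and the fallback comes back to the route at 13.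

Further compounds
F1 | step 6 | 2-butanoyl-3,5-dihydroxy-4,4-dimethylcyclohexa-2,5-dien-1-one (butyrylfilicinic acid) | CCCC(=O)C1=C(O)C(C)(C)C(O)=CC1=O
F2 | step 6 | 2-butanoyl-6-[(dimethylamino)methyl]-3,5-dihydroxy-4,4-dimethylcyclohexa-2,5-dien-1-one | CCCC(=O)C1=C(O)C(C)(C)C(O)=C(CN(C)C)C1=O
F3 | step 5 | bis{3-butanoyl-5-[(dimethylamino)methyl]-2,4,6-trihydroxyphenyl}methane | CCCC(=O)c1c(O)c(CN(C)C)c(O)c(Cc2c(O)c(CN(C)C)c(O)c(C(=O)CCC)c2O)c1O
F4 | step 3 | 1-[3-(3-butanoyl-2,4,6-trihydroxybenzyl)-2,4,6-trihydroxy-5-methylphenyl]butan-1-one | CCCC(=O)c1c(O)c(C)c(O)c(Cc2c(O)cc(O)c(C(=O)CCC)c2O)c1O
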